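**Retrosynthetic overview**
1. Target 9 ⇐ chalcone 8 by chemoselective hydrogenation of the enone C=C; 8 ⇐ Claisen–Schmidt union of ring A ketone 3 and ring B aldehyde 6.
2. Ketone 3 ⇐ prenyl triphenol 2 by closing the chroman O–C(Me)2 bond onto the 4-OH (key C–O bond, proposed new site-selective cobalt-hydride hydroalkoxylation); 2 ⇐ phloroacetophenone 1 + prenyl bromide.
3. Aldehyde 6 ⇐ Stille prenylation of bromide 5 ⇐ regioselective 4-O-methylation of 3-bromo-4,5-dihydroxybenzaldehyde 4.
4. Ring order: both benzene rings are bought; the pyran ring of the chroman is the only ring made, and it is closed before the fragments are joined, so the ring B prenyl group never meets the cyclisation conditions.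

Assumption: the target has no stereocentre and no E/Z-defined alkene (the prenyl terminus carries two methyls), so it is achiral; the route delivers that single compound and needs no stereocontrol.

**Step 1**
Reactants: 1 2,4,6-trihydroxyacetophenone
Product: 2 1-[2,4,6-trihydroxy-3-(3-methylbut-2-en-1-yl)phenyl]ethan-1-one
Conditions: prenyl bromide (1.0 equiv), 10% aq. KOH (1.1 equiv), 0 °C to rt, 3 h; then 1 M HCl
Reagents that add atoms: 1-bromo-3-methylbut-2-ene (prenyl bromide), CC(C)=CCBr
Why: The acylphloroglucinol phenoxide is ambident and in water alkylates at carbon, so direct C-prenylation (SN2 C-alkylation) at the equivalent C3/C5 positions gives the mono-C-prenyl ketone in the usual moderate yield; no stereocentre is formed.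

**Step 2**
Reactants: 2 1-[2,4,6-trihydroxy-3-(3-methylbut-2-en-1-yl)phenyl]ethan-1-one
Product: 3 1-(5,7-dihydroxy-2,2-dimethylchroman-6-yl)ethan-1-one (chroman = 3,4-dihydro-2H-chromene)
Conditions: Co(salen) complex C36H52CoN2O2 (divalent cobalt, N,N'-bis(3,5-di-tert-butylsalicylidene)cyclohexane-1,2-diamine ligand, 5 mol%), N-fluoro-2,4,6-trimethylpyridinium triflate (1.5 equiv), (Me2SiH)2O (1.5 equiv), 2,4,6-collidine (1.0 equiv), acetone/PhCF3 1:1, 0 °C to rt, Ar
Reagents that add atoms: none
Why: Proposed new method: acidity-gated cobalt-hydride hydrogen-atom-transfer cycloisomerisation, in which the cobalt hydride formed from the divalent cobalt salen, the N–F oxidant and the silane gives H• to the prenyl CH= carbon, the tertiary radical is oxidised through an alkylcobalt to a tertiary cation equivalent, and under collidine buffering only the most acidic 4-OH (para to the acetyl) is available as phenoxide while the 2-OH stays locked in the C=O chelate, so O4 closes the six-membered ring in a Markovnikov sense under acid-free kinetic control; the closest known reaction type is the cobalt-salen radical–polar crossover intramolecular hydroalkoxylation of unactivated alkenols, not yet shown for choosing between two phenolic OH groups of an unprotected acylphloroglucinol; no stereocentre is formed.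

**Step 3**
Reactants: 4 3-bromo-4,5-dihydroxybenzaldehyde
Product: 5 3-bromo-5-hydroxy-4-methoxybenzaldehyde
Conditions: MeI (1.05 equiv), Li2CO3 (1.2 equiv), DMF, 40 °C, 16 h
Reagents that add atoms: iodomethane, CI
Why: The 4-OH, para to the aldehyde and ortho to bromine, is the most acidic phenol, so the weak base forms only that phenoxide and the Williamson O-methylation is regioselective; no stereocentre is formed.

**Step 4**
Reactants: 5 3-bromo-5-hydroxy-4-methoxybenzaldehyde
Product: 6 3-hydroxy-4-methoxy-5-(3-methylbut-2-en-1-yl)benzaldehyde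
Conditions: tributyl(prenyl)stannane (1.3 equiv), Pd(PPh3)4 (5 mol%), DMF, 100 °C, Ar
Reagents that add atoms: tributyl(3-methylbut-2-en-1-yl)stannane, CCCC[Sn](CCCC)(CCCC)CC=C(C)C
Why: Stille cross-coupling of the aryl bromide with the allylic stannane gives the linear prenyl arene by reductive elimination at the less hindered allyl terminus and tolerates the free phenol and the aldehyde; no stereocentre is formed.

**Step 5**
Reactants: 3 1-(5,7-dihydroxy-2,2-dimethylchroman-6-yl)ethan-1-one; 6 3-hydroxy-4-methoxy-5-(3-methylbut-2-en-1-yl)benzaldehyde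
Product: 8 (E)-1-(5,7-dihydroxy-2,2-dimethylchroman-6-yl)-3-[3-hydroxy-4-methoxy-5-(3-methylbut-2-en-1-yl)phenyl]prop-2-en-1-one, via beta-hydroxy ketone aldol adduct 7 (not isolated)
Conditions: KOH (40% aq., 10 equiv), EtOH, Ar, rt, 36 h; then 1 M HCl at 0 °C to pH 4
Reagents that add atoms: none
Why: Claisen–Schmidt condensation, in which the methyl ketone enolate adds to the non-enolisable aldehyde (its meta-phenoxide does not deactivate the carbonyl) and E1cB dehydration gives the more stable (E)-enone, erasing the racemic carbinol centre of 7.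

**Step 6**
Reactants: 8 (E)-1-(5,7-dihydroxy-2,2-dimethylchroman-6-yl)-3-[3-hydroxy-4-methoxy-5-(3-methylbut-2-en-1-yl)phenyl]prop-2-en-1-one
Product: 9 1-(5,7-dihydroxy-2,2-dimethylchroman-6-yl)-3-[3-hydroxy-4-methoxy-5-(3-methylbut-2-en-1-yl)phenyl]propan-1-one (target CNP0408176.0)
Conditions: H2 (1–3 atm), RhCl(PPh3)3 (5 mol%), THF, rt
Reagents that add atoms: none
Why: Homogeneous hydrogenation with RhCl(PPh3)3 reduces the unhindered, electron-poor disubstituted enone C=C much faster than the isolated trisubstituted prenyl alkene and leaves the aryl ketone untouched; no stereocentre is formed.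

**Compound list**
1 | 2,4,6-trihydroxyacetophenone (phloroacetophenone) | CC(=O)c1c(O)cc(O)cc1O | starting material
2 | 1-[2,4,6-trihydroxy-3-(3-methylbut-2-en-1-yl)phenyl]ethan-1-one | CC(=O)c1c(O)cc(O)c(CC=C(C)C)c1O | intermediate
3 | 1-(5,7-dihydroxy-2,2-dimethylchroman-6-yl)ethan-1-one | CC(=O)c1c(O)cc2c(c1O)CCC(C)(C)O2 | intermediate
4 | 3-bromo-4,5-dihydroxybenzaldehyde | O=Cc1cc(O)c(O)c(Br)c1 | starting material
5 | 3-bromo-5-hydroxy-4-methoxybenzaldehyde | COc1c(O)cc(C=O)cc1Br | intermediate
6 | 3-hydroxy-4-methoxy-5-(3-methylbut-2-en-1-yl)benzaldehyde | COc1c(O)cc(C=O)cc1CC=C(C)C | intermediate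
7 | 1-(5,7-dihydroxy-2,2-dimethylchroman-6-yl)-3-hydroxy-3-[3-hydroxy-4-methoxy-5-(3-methylbut-2-en-1-yl)phenyl]propan-1-one (racemic aldol adduct, not isolated) | COc1c(O)cc(C(O)CC(=O)c2c(O)cc3c(c2O)CCC(C)(C)O3)cc1CC=C(C)C | intermediate
8 | (E)-1-(5,7-dihydroxy-2,2-dimethylchroman-6-yl)-3-[3-hydroxy-4-methoxy-5-(3-methylbut-2-en-1-yl)phenyl]prop-2-en-1-one | COc1c(O)cc(/C=C/C(=O)c2c(O)cc3c(c2O)CCC(C)(C)O3)cc1CC=C(C)C | intermediate
9 | 1-(5,7-dihydroxy-2,2-dimethylchroman-6-yl)-3-[3-hydroxy-4-methoxy-5-(3-methylbut-2-en-1-yl)phenyl]propan-1-one (achiral) | COc1c(O)cc(CCC(=O)c2c(O)cc3c(c2O)CCC(C)(C)O3)cc1CC=C(C)C | target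

**Step count**
Total steps: 6. Longest linear sequence: 4 steps (1 → 2 → 3 → 8 → 9, or 4 → 5 → 6 → 8 → 9).

**Three steps most likely to fail**

Step 2 (proposed new cyclisation). The risks are closure through the chelated 2-OH to the 8-acetyl isomer, ring fluorination of the electron-rich arene by the N–F oxidant, and slow hydrogen-atom transfer to the trisubstituted alkene. The fallback uses known chemistry, sets out from 1 and comes back at 3. O4-selective alkylation of 1 with 3-chloro-3-methylbut-1-yne (K2CO3, KI, CuI cat., acetone, reflux) gives the aryl propargyl ether 1-[2,6-dihydroxy-4-(2-methylbut-3-yn-2-yloxy)phenyl]ethan-1-one F1. Heating in N,N-diethylaniline at 150 °C triggers the propargyl Claisen rearrangement to the allenylphenol 1-[2,4,6-trihydroxy-3-(3-methylbuta-1,2-dien-1-yl)phenyl]ethan-1-one F2 (not isolated), which closes by 1,5-hydrogen shift and oxa-6π electrocyclisation to the chromene 1-(5,7-dihydroxy-2,2-dimethyl-2H-chromen-6-yl)ethan-1-one F3. Hydrogenation (H2, Pd/C, EtOAc) saturates the chromene double bond and gives 3. The regiochemistry is fixed because the pyran oxygen is the one that was alkylated and the two ortho carbons are equivalent.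

Step 5 (unprotected Claisen–Schmidt). The risks are sluggish enolate chemistry of the bis-phenoxide and partial closure of the 2',6'-dihydroxychalcone to the flavanone on acidification. The pairing itself has close precedent: a 4-O-alkylated 2,6-dihydroxyacetophenone and an isovanillin-type aldehyde condense in aqueous KOH on the way to neohesperidin dihydrochalcone. The fallback sets out from 3 and 6 and comes back at 9. Chloromethyl methyl ether and i-Pr2NEt in CH2Cl2 convert 3 into the mono-MOM ketone 1-[5-hydroxy-7-(methoxymethoxy)-2,2-dimethylchroman-6-yl]ethan-1-one F4 and 6 into 4-methoxy-3-(methoxymethoxy)-5-(3-methylbut-2-en-1-yl)benzaldehyde F5. Condensation (KOH, EtOH/H2O, rt) passes through the aldol adduct 3-hydroxy-1-[5-hydroxy-7-(methoxymethoxy)-2,2-dimethylchroman-6-yl]-3-[4-methoxy-3-(methoxymethoxy)-5-(3-methylbut-2-en-1-yl)phenyl]propan-1-one F6 (not isolated) to the protected chalcone (E)-1-[5-hydroxy-7-(methoxymethoxy)-2,2-dimethylchroman-6-yl]-3-[4-methoxy-3-(methoxymethoxy)-5-(3-methylbut-2-en-1-yl)phenyl]prop-2-en-1-one F7. Hydrogenation as in step 6 (H2, RhCl(PPh3)3, THF) gives the protected dihydrochalcone 1-[5-hydroxy-7-(methoxymethoxy)-2,2-dimethylchroman-6-yl]-3-[4-methoxy-3-(methoxymethoxy)-5-(3-methylbut-2-en-1-yl)phenyl]propan-1-one F8. Removal of both MOM groups (3 M HCl, MeOH, rt) gives 9; the ring B prenyl has no ortho hydroxyl and survives the brief dilute acid.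

Step 6 (chemoselective hydrogenation). The risks are partial saturation of the prenyl group and chalcone-to-flavanone isomerisation before the reduction is complete. The fallback installs the prenyl group last; it sets out from 3 and 5 and comes back at 9. Claisen–Schmidt condensation of 3 with the bromo aldehyde 5 (KOH, EtOH/H2O) passes through the aldol adduct 3-(3-bromo-5-hydroxy-4-methoxyphenyl)-1-(5,7-dihydroxy-2,2-dimethylchroman-6-yl)-3-hydroxypropan-1-one F9 (not isolated) to the bromo chalcone (E)-3-(3-bromo-5-hydroxy-4-methoxyphenyl)-1-(5,7-dihydroxy-2,2-dimethylchroman-6-yl)prop-2-en-1-one F10. With no prenyl present, this is hydrogenated over sulfided Pt/C (H2, EtOAc), which spares the aryl bromide, to the bromo dihydrochalcone 3-(3-bromo-5-hydroxy-4-methoxyphenyl)-1-(5,7-dihydroxy-2,2-dimethylchroman-6-yl)propan-1-one F11. Stille prenylation (tributyl(prenyl)stannane, Pd(PPh3)4, DMF, 100 °C) then gives 9.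

**Further compounds**
F1 | step 2 | 1-[2,6-dihydroxy-4-(2-methylbut-3-yn-2-yloxy)phenyl]ethan-1-one | CC(=O)c1c(O)cc(OC(C)(C)C#C)cc1O
F2 | step 2 | 1-[2,4,6-trihydroxy-3-(3-methylbuta-1,2-dien-1-yl)phenyl]ethan-1-one (not isolated) | CC(=O)c1c(O)cc(O)c(C=C=C(C)C)c1O
F3 | step 2 | 1-(5,7-dihydroxy-2,2-dimethyl-2H-chromen-6-yl)ethan-1-one | CC(=O)c1c(O)cc2c(c1O)C=CC(C)(C)O2
F4 | step 5 | 1-[5-hydroxy-7-(methoxymethoxy)-2,2-dimethylchroman-6-yl]ethan-1-one | CC(=O)c1c(OCOC)cc2c(c1O)CCC(C)(C)O2
F5 | step 5 | 4-methoxy-3-(methoxymethoxy)-5-(3-methylbut-2-en-1-yl)benzaldehyde | COCOc1cc(C=O)cc(CC=C(C)C)c1OC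
F6 | step 5 | 3-hydroxy-1-[5-hydroxy-7-(methoxymethoxy)-2,2-dimethylchroman-6-yl]-3-[4-methoxy-3-(methoxymethoxy)-5-(3-methylbut-2-en-1-yl)phenyl]propan-1-one (racemic, not isolated) | COCOc1cc(C(O)CC(=O)c2c(OCOC)cc3c(c2O)CCC(C)(C)O3)cc(CC=C(C)C)c1OC
F7 | step 5 | (E)-1-[5-hydroxy-7-(methoxymethoxy)-2,2-dimethylchroman-6-yl]-3-[4-methoxy-3-(methoxymethoxy)-5-(3-methylbut-2-en-1-yl)phenyl]prop-2-en-1-one | COCOc1cc(/C=C/C(=O)c2c(OCOC)cc3c(c2O)CCC(C)(C)O3)cc(CC=C(C)C)c1OC
F8 | step 5 | 1-[5-hydroxy-7-(methoxymethoxy)-2,2-dimethylchroman-6-yl]-3-[4-methoxy-3-(methoxymethoxy)-5-(3-methylbut-2-en-1-yl)phenyl]propan-1-one | COCOc1cc(CCC(=O)c2c(OCOC)cc3c(c2O)CCC(C)(C)O3)cc(CC=C(C)C)c1OC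
F9 | step 6 | 3-(3-bromo-5-hydroxy-4-methoxyphenyl)-1-(5,7-dihydroxy-2,2-dimethylchroman-6-yl)-3-hydroxypropan-1-one (racemic, not isolated) | COc1c(O)cc(C(O)CC(=O)c2c(O)cc3c(c2O)CCC(C)(C)O3)cc1Br
F10 | step 6 | (E)-3-(3-bromo-5-hydroxy-4-methoxyphenyl)-1-(5,7-dihydroxy-2,2-dimethylchroman-6-yl)prop-2-en-1-one | COc1c(O)cc(/C=C/C(=O)c2c(O)cc3c(c2O)CCC(C)(C)O3)cc1Br
F11 | step 6 | 3-(3-bromo-5-hydroxy-4-methoxyphenyl)-1-(5,7-dihydroxy-2,2-dimethylchroman-6-yl)propan-1-one | COc1c(O)cc(CCC(=O)c2c(O)cc3c(c2O)CCC(C)(C)O3)cc1Br
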